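**Retrosynthetic overview**
1. Endgame: TES removal ⇐ angeloylation of O6 ⇐ hydroxyl-directed epoxidation of the Z C4=C5 bond ⇐ α-methylenation at C11 ⇐ 1,2-reduction of a C6 enone.
2. Key disconnection C5–C6: the ten-membered carbocycle comes from ring expansion of a seven-membered lactone (O1–C1–C10–C9–C8–C7–C6). The C5 alkenyllithium of the C2–C5 arm on C1 attacks the lactone carbonyl C6, and O1 leaves the ring as the C1 alkoxide.
3. Enabling feature: the oxygen of the free C1 hydroxyl and the carbinol carbon C6 lie 1,6 across the ten-membered ring, and C4=C5 is Z. O1 can therefore hold C6 as an ester, and C5 reaches C6 through a seven-membered, 11-oxabicyclo[4.4.1]-type intermediate instead of a ten-membered transition state.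
4. Bis-lactone ⇐ strain-driven translactonisation of a cis-β-lactone (C6–C7–C8–O8) ⇐ catalytic asymmetric ketene–aldehyde cyclocondensation. Aldehyde ⇐ CBS reduction (C1), alkenyllithium addition, Z-selective carbocupration of propyne.
5. Order of ring formation: four-membered lactone (temporary) → seven-membered lactone (temporary) together with the five-membered lactone → ten-membered carbocycle → oxirane.

Key step: step 11

Remark: atom numbers C1–C15 are the germacrane numbers of the target (C1 = CHOH, C4/C5 = oxirane carbons, C6 = CH–O–angeloyl, C7/C8 = lactone fusion, C10=C14 and C11=C13 = the two methylene groups, C12 = lactone C=O) and are used for all intermediates; the configuration written in the SMILES, (1S,4R,5S,6S,7R,8S) with a cis-oxirane (C3 and C6 on the same side) and a (Z)-2-methylbut-2-enoate, is taken as absolute; α is the ring face that carries H-7, O1, the oxirane O, O6 and O8.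

Step 1
Reactants: 1 2-(2-bromoethyl)-1,3-dioxolane; 2 propyne
Product: 5 2-[(3Z)-4-iodo-3-methylbut-3-en-1-yl]-1,3-dioxolane, via Grignard reagent 3 (not isolated), via alkenylcopper 4 (not isolated)
Conditions: Mg, THF, 25 °C; CuBr·SMe2, Et2O/SMe2, −45 °C; 2, −25 °C; I2, THF, −78 to 0 °C
Reagents that add atoms: iodine (II); magnesium ([Mg], in 3 only); CuBr·SMe2 ([Cu]Br.CSC, copper in 4 only)
Why: Normant syn-carbocupration of propyne puts the alkyl group on the internal carbon with copper cis to it, and iodinolysis with retention fixes the Z C4=C5 geometry (C3 and iodine cis).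

Step 2
Reactants: 5 2-[(3Z)-4-iodo-3-methylbut-3-en-1-yl]-1,3-dioxolane
Product: 6 (4Z)-5-iodo-4-methylpent-4-enal
Conditions: 1 M HCl, acetone, 40 °C
Reagents that add atoms: water (O)
Why: Acid-catalysed acetal hydrolysis frees the C1 aldehyde, and the alkenyl iodide is inert to dilute acid.

Step 3
Reactants: 7 3-bromobut-3-en-1-ol
Product: 8 [(3-bromobut-3-en-1-yl)oxy]triethylsilane
Conditions: TESCl, imidazole, CH2Cl2, 0 °C
Reagents that add atoms: chlorotriethylsilane (CC[Si](Cl)(CC)CC)
Why: Standard silylation masks the C8 hydroxyl as an ether that step 8 can oxidise directly.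

Step 4
Reactants: 8 [(3-bromobut-3-en-1-yl)oxy]triethylsilane; 6 (4Z)-5-iodo-4-methylpent-4-enal
Product: 10 rac-(7Z)-8-iodo-7-methyl-3-methylidene-1-[(triethylsilyl)oxy]oct-7-en-4-ol, via alkenyllithium 9 (not isolated)
Conditions: 8, t-BuLi (2 equiv), Et2O, −78 °C; then 6, −78 °C; H2O
Reagents that add atoms: tert-butyllithium ([Li]C(C)(C)C, lithium in 9 only)
Why: Bromine–lithium exchange and 1,2-addition form C1–C10; carbonyl addition at −78 °C outruns iodine–lithium exchange with the alkenyl iodide, and the racemic C1 centre is corrected in steps 5 and 6.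

Step 5
Reactants: 10 rac-(7Z)-8-iodo-7-methyl-3-methylidene-1-[(triethylsilyl)oxy]oct-7-en-4-ol
Product: 11 (7Z)-8-iodo-7-methyl-3-methylidene-1-[(triethylsilyl)oxy]oct-7-en-4-one
Conditions: Dess–Martin periodinane, CH2Cl2, 0 °C to rt
Reagents that add atoms: none
Why: Dess–Martin oxidation of the allylic alcohol is mild and leaves the silyl ether and the alkenyl iodide untouched.

Step 6
Reactants: 11 (7Z)-8-iodo-7-methyl-3-methylidene-1-[(triethylsilyl)oxy]oct-7-en-4-one
Product: 12 (4S,7Z)-8-iodo-7-methyl-3-methylidene-1-[(triethylsilyl)oxy]oct-7-en-4-ol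
Conditions: (R)-Me-CBS oxazaborolidine (20 mol %), catecholborane, toluene, −78 °C; pH 7 buffer
Reagents that add atoms: none
Why: Corey–Bakshi–Shibata reduction; the α-branched alkenyl group (C10) acts as the large substituent, so the (R)-catalyst should set C1 as S, and catecholborane at −78 °C does not hydroborate the alkenes.

Step 7
Reactants: 12 (4S,7Z)-8-iodo-7-methyl-3-methylidene-1-[(triethylsilyl)oxy]oct-7-en-4-ol
Product: 13 (4S,7Z)-8-iodo-7-methyl-3-methylidene-1,4-bis[(triethylsilyl)oxy]oct-7-ene
Conditions: TESCl, imidazole, DMF, 0 °C to rt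
Reagents that add atoms: chlorotriethylsilane (CC[Si](Cl)(CC)CC)
Why: Silylation blocks O1 during the build-up of C6–C8 without touching C1.

Step 8
Reactants: 13 (4S,7Z)-8-iodo-7-methyl-3-methylidene-1,4-bis[(triethylsilyl)oxy]oct-7-ene
Product: 14 (4S,7Z)-8-iodo-7-methyl-3-methylidene-4-[(triethylsilyl)oxy]oct-7-enal
Conditions: (COCl)2, DMSO, CH2Cl2, −78 to −40 °C; Et3N, −78 to −20 °C; cold pH 7 buffer
Reagents that add atoms: none
Why: Under Swern conditions a primary triethylsilyl ether is converted directly into the aldehyde while a secondary one survives, and the cold neutral quench keeps C10=C14 out of conjugation.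

Step 9
Reactants: 14 (4S,7Z)-8-iodo-7-methyl-3-methylidene-4-[(triethylsilyl)oxy]oct-7-enal; 15 methyl 4-chloro-4-oxobutanoate
Product: 17 methyl [(3R,4S)-4-{(3S,6Z)-7-iodo-6-methyl-2-methylidene-3-[(triethylsilyl)oxy]hept-6-en-1-yl}-2-oxooxetan-3-yl]acetate (cis-β-lactone C6–C7–C8–O8), via ketene 16 (not isolated)
Conditions: O-trimethylsilylquinine (15 mol %), LiClO4, i-Pr2NEt, CH2Cl2/Et2O, −78 °C, slow addition of 15
Reagents that add atoms: none
Why: Cinchona-alkaloid-catalysed acyl halide–aldehyde cyclocondensation (ketene–aldehyde [2+2] through an ammonium enolate); the quinine-series catalyst should fix C7 as R, and the closed lithium-bridged transition state gives the cis relation that sets C8 as S, independently of the remote C1.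

Step 10
Reactants: 17 cis-β-lactone
Product: 20 trans-fused bis-lactone (1S,7R,8S; five-membered lactone C12–O8 and seven-membered lactone C6–O1; C1 carries the (3Z)-4-iodo-3-methylbut-3-enyl arm; C10=C14 exocyclic), via hydroxy β-lactone 18 (not isolated), via seven-membered lactone hydroxy ester 19 (not isolated)
Conditions: HF·pyridine, pyridine, THF, 0 °C; then CSA (10 mol %), 5 Å molecular sieves, toluene (2 mM), 45 °C
Reagents that add atoms: none
Why: After desilylation, acid-catalysed translactonisation is driven by release of the four-membered-ring strain; O1 takes over the acyl carbon C6, the freed O8 closes the five-membered lactone on the methyl ester, and because only acyl–oxygen bonds break, C1, C7 and C8 are retained (cis-β-lactone maps onto the trans five-membered lactone).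

Step 11
Reactants: 20 trans-fused bis-lactone
Product: 24 (4Z)-1α-(triethylsilyloxy)-6-oxogermacra-4,10(14)-dien-12,8α-olide (1S,7R,8S), via alkenyllithium 21 (not isolated), via bridged hemiketal alkoxide 22 (not isolated), via enone lithium alkoxide 23 (not isolated)
Conditions: t-BuLi (2.0 equiv), THF/Et2O/pentane 4:1:1, −100 °C; to −40 °C; TESCl, −40 to 0 °C
Reagents that add atoms: tert-butyllithium ([Li]C(C)(C)C, lithium in 21 to 23 only); chlorotriethylsilane (CC[Si](Cl)(CC)CC)
Why: Iodine–lithium exchange at −100 °C is faster than attack of tert-butyllithium on either lactone and gives the configurationally stable Z-alkenyllithium 21, whose C5 adds to the seven-membered-lactone carbonyl C6 to form the bridged hemiketal alkoxide 22, which collapses on warming with expulsion of O1 to the enone alkoxide 23 that TESCl caps. The closest known reaction type is the halogen–metal-exchange-initiated intramolecular nucleophilic acyl substitution on esters and lactones (Parham-type cyclisation and its SmI2-promoted ring-expanding variants that turn lactones into eight- and nine-membered hydroxy ketones). C5–C6 bond formation is a 7-exo-trig addition that closes the ring O1–C1–C2–C3–C4–C5–C6, and cleavage of C6–O1 then merges this ring and the lactone ring into the ten-membered carbocycle, so no ten-membered transition state is needed. No new stereocentre remains in 24 (C6 of 22 is transient), C1, C7 and C8 are not touched, and the Z geometry of C4=C5 is carried over with retention. The step needs C6 to react rather than the five-membered-lactone carbonyl C12, which the tether (seven- against ten-membered approach) and the more reactive cisoid seven-membered ester secure; it needs addition to beat deprotonation at C7 or C11, which the low temperature favours; over-addition is excluded because each molecule holds one carbanion. The driving force is the change from C–Li to O–Li together with loss of seven-membered-lactone strain and gain of enone conjugation, and the same operation frees and marks O1, the only hydroxyl the target keeps.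

Step 12
Reactants: 24 (4Z)-1α-(triethylsilyloxy)-6-oxogermacra-4,10(14)-dien-12,8α-olide
Product: 25 (4Z)-6α-hydroxy-1α-(triethylsilyloxy)germacra-4,10(14)-dien-12,8α-olide (1S,6R,7S,8S)
Conditions: NaBH4, CeCl3·7H2O, MeOH, −78 °C
Reagents that add atoms: none
Why: Luche reduction gives 1,2-addition; in the ten-membered Z-enone the C6=O bond stands roughly perpendicular to the ring and eclipses C7–H on the α face, away from C11, so peripheral hydride attack should leave O6 on the α face as in the target.

Step 13
Reactants: 25 (4Z)-6α-hydroxy-1α-(triethylsilyloxy)germacra-4,10(14)-dien-12,8α-olide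
Product: 28 (4Z)-6α-hydroxy-1α-(triethylsilyloxy)germacra-4,10(14),11(13)-trien-12,8α-olide (1S,6R,7S,8S), via Mannich base 26 (not isolated), via methiodide 27 (not isolated)
Conditions: LDA (2.3 equiv), THF, −78 °C; Me2N=CH2 I, −78 °C to rt; H2O; MeI, THF/MeOH, rt; aq. NaHCO3, CH2Cl2
Reagents that add atoms: Eschenmoser's salt (C=[N+](C)C.[I-]); iodomethane (CI, methyl in 27 only)
Why: Lactone-enolate Mannich reaction followed by quaternisation and Hofmann-type elimination is the standard α-methylenation; the O6 alkoxide cannot translactonise because C12 is enolised, and the C11 centre of 26 is transient.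

Step 14
Reactants: 28 (4Z)-6α-hydroxy-1α-(triethylsilyloxy)germacra-4,10(14),11(13)-trien-12,8α-olide
Product: 29 4α,5α-epoxy-6α-hydroxy-1α-(triethylsilyloxy)germacra-10(14),11(13)-dien-12,8α-olide (1S,4R,5S,6S,7S,8S)
Conditions: VO(acac)2 (5 mol %), t-BuOOH, CH2Cl2, 0 °C
Reagents that add atoms: tert-butyl hydroperoxide (CC(C)(C)OO)
Why: Hydroxyl-directed vanadium-catalysed epoxidation delivers oxygen to the face of the Z C4=C5 bond syn to O6, as known for medium-ring (Z)-cycloalk-2-enols; this sets C4 (R) and C5 (S) as the cis-oxirane, while the silylated allylic C10=C14 and the electron-poor C11=C13 stay intact.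

Step 15
Reactants: 29 epoxy alcohol; 30 angelic acid ((Z)-2-methylbut-2-enoic acid)
Product: 32 6α-angeloyloxy-4α,5α-epoxy-1α-(triethylsilyloxy)germacra-10(14),11(13)-dien-12,8α-olide (1S,4R,5S,6S,7R,8S), via mixed anhydride 31 (not isolated)
Conditions: 30, 2,4,6-trichlorobenzoyl chloride, Et3N, toluene, rt; then 29, toluene, 80 °C
Reagents that add atoms: 2,4,6-trichlorobenzoyl chloride (O=C(Cl)c1c(Cl)cc(Cl)cc1Cl, in 31 only)
Why: Yamaguchi-type mixed-anhydride acylation run without a nucleophilic amine catalyst is the established way to make angelates without Z-to-E isomerisation; only O6 is free, and C6 is retained.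

Step 16
Reactants: 32 TES ether of the target
Product: 33 target, 6α-angeloyloxy-4α,5α-epoxy-1α-hydroxygermacra-10(14),11(13)-dien-12,8α-olide (1S,4R,5S,6S,7R,8S)
Conditions: HF·pyridine, pyridine, THF, 0 °C
Reagents that add atoms: none
Why: Buffered fluoride cleaves the labile secondary triethylsilyl ether quickly, and the trisubstituted oxirane, the angelate and the α-methylene lactone tolerate these conditions.

**Compound list**
1 | 2-(2-bromoethyl)-1,3-dioxolane | BrCCC1OCCO1 | starting material
2 | propyne | CC#C | starting material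
3 | [2-(1,3-dioxolan-2-yl)ethyl]magnesium bromide | Br[Mg]CCC1OCCO1 | intermediate
4 | (1Z)-[4-(1,3-dioxolan-2-yl)-2-methylbut-1-en-1-yl]copper | C1COC(O1)CC/C(C)=C\[Cu] | intermediate
5 | 2-[(3Z)-4-iodo-3-methylbut-3-en-1-yl]-1,3-dioxolane | C1COC(O1)CC/C(C)=C\I | intermediate
6 | (4Z)-5-iodo-4-methylpent-4-enal | O=CCC/C(C)=C\I | intermediate
7 | 3-bromobut-3-en-1-ol | OCCC(Br)=C | starting material
8 | [(3-bromobut-3-en-1-yl)oxy]triethylsilane | CC[Si](CC)(CC)OCCC(Br)=C | intermediate
9 | {4-[(triethylsilyl)oxy]but-1-en-2-yl}lithium | CC[Si](CC)(CC)OCCC([Li])=C | intermediate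
10 | rac-(7Z)-8-iodo-7-methyl-3-methylidene-1-[(triethylsilyl)oxy]oct-7-en-4-ol | CC[Si](CC)(CC)OCCC(=C)C(O)CC/C(C)=C\I | intermediate
11 | (7Z)-8-iodo-7-methyl-3-methylidene-1-[(triethylsilyl)oxy]oct-7-en-4-one | CC[Si](CC)(CC)OCCC(=C)C(=O)CC/C(C)=C\I | intermediate
12 | (4S,7Z)-8-iodo-7-methyl-3-methylidene-1-[(triethylsilyl)oxy]oct-7-en-4-ol | CC[Si](CC)(CC)OCCC(=C)[C@@H](O)CC/C(C)=C\I | intermediate
13 | (4S,7Z)-8-iodo-7-methyl-3-methylidene-1,4-bis[(triethylsilyl)oxy]oct-7-ene | CC[Si](CC)(CC)OCCC(=C)[C@@H](O[Si](CC)(CC)CC)CC/C(C)=C\I | intermediate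
14 | (4S,7Z)-8-iodo-7-methyl-3-methylidene-4-[(triethylsilyl)oxy]oct-7-enal | O=CCC(=C)[C@@H](O[Si](CC)(CC)CC)CC/C(C)=C\I | intermediate
15 | methyl 4-chloro-4-oxobutanoate | COC(=O)CCC(=O)Cl | starting material
16 | (methoxycarbonylmethyl)ketene | COC(=O)CC=C=O | intermediate
17 | cis-β-lactone, (3R,4S)-oxetan-2-one with C1-(S)-OTES side chain | COC(=O)C[C@H]1C(=O)O[C@H]1CC(=C)[C@@H](O[Si](CC)(CC)CC)CC/C(C)=C\I | intermediate
18 | hydroxy β-lactone (17 without TES) | COC(=O)C[C@H]1C(=O)O[C@H]1CC(=C)[C@@H](O)CC/C(C)=C\I | intermediate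
19 | seven-membered lactone (C6–O1) with free 8-OH and C7-CH2CO2Me, (1S,7R,8S) | COC(=O)C[C@H]1C(=O)O[C@@H](CC/C(C)=C\I)C(=C)C[C@@H]1O | intermediate
20 | trans-fused bis-lactone, (1S,7R,8S) | C1C(=O)O[C@H]2CC(=C)[C@H](CC/C(C)=C\I)OC(=O)[C@H]12 | intermediate
21 | Z-alkenyllithium of 20 | C1C(=O)O[C@H]2CC(=C)[C@H](CC/C(C)=C\[Li])OC(=O)[C@H]12 | intermediate
22 | bridged lithium hemiketal alkoxide (O1 bridges C1 and C6) | C1C(=O)O[C@H]2CC(=C)[C@@H]3CC/C(C)=C\[C@@](O[Li])(O3)[C@H]12 | intermediate
23 | lithium 1α-alkoxide of the ten-membered Z-enone | C1C(=O)O[C@H]2CC(=C)[C@@H](O[Li])CC/C(C)=C\C(=O)[C@H]12 | intermediate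
24 | (4Z)-1α-(triethylsilyloxy)-6-oxogermacra-4,10(14)-dien-12,8α-olide | C1C(=O)O[C@H]2CC(=C)[C@@H](O[Si](CC)(CC)CC)CC/C(C)=C\C(=O)[C@H]12 | intermediate
25 | (4Z)-6α-hydroxy-1α-(triethylsilyloxy)germacra-4,10(14)-dien-12,8α-olide | C1C(=O)O[C@H]2CC(=C)[C@@H](O[Si](CC)(CC)CC)CC/C(C)=C\[C@@H](O)[C@H]12 | intermediate
26 | 13-(dimethylamino) Mannich base of 25 (CH2NMe2 trans to C6) | CN(C)C[C@H]1C(=O)O[C@H]2CC(=C)[C@@H](O[Si](CC)(CC)CC)CC/C(C)=C\[C@@H](O)[C@H]12 | intermediate
27 | methiodide of 26 | C[N+](C)(C)C[C@H]1C(=O)O[C@H]2CC(=C)[C@@H](O[Si](CC)(CC)CC)CC/C(C)=C\[C@@H](O)[C@H]12.[I-] | intermediate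
28 | (4Z)-6α-hydroxy-1α-(triethylsilyloxy)germacra-4,10(14),11(13)-trien-12,8α-olide | C=C1C(=O)O[C@H]2CC(=C)[C@@H](O[Si](CC)(CC)CC)CC/C(C)=C\[C@@H](O)[C@H]12 | intermediate
29 | 4α,5α-epoxy-6α-hydroxy-1α-(triethylsilyloxy)germacra-10(14),11(13)-dien-12,8α-olide | C=C1C(=O)O[C@H]2CC(=C)[C@@H](O[Si](CC)(CC)CC)CC[C@@]3(C)O[C@H]3[C@@H](O)[C@H]12 | intermediate
30 | angelic acid | C/C=C(/C)C(=O)O | starting material
31 | angelic 2,4,6-trichlorobenzoic anhydride | C/C=C(/C)C(=O)OC(=O)c1c(Cl)cc(Cl)cc1Cl | intermediate
32 | 1-O-TES ether of the target | C=C1C(=O)O[C@H]2CC(=C)[C@@H](O[Si](CC)(CC)CC)CC[C@@]3(C)O[C@H]3[C@@H](OC(=O)/C(C)=C\C)[C@H]12 | intermediate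
33 | target CNP0104965.1 | C=C1C(=O)O[C@H]2CC(=C)[C@@H](O)CC[C@@]3(C)O[C@H]3[C@@H](OC(=O)/C(C)=C\C)[C@H]12 | target

Total step count: 16. Longest linear sequence: 15 steps (steps 1, 2 and 4 to 16; step 3 is a one-step branch).

**Steps most likely to fail**

1. Step 11.
- What may go wrong: proton transfer from C7–H or C11–H to the alkenyllithium, followed by β-elimination of the O8 carboxylate; direct attack of tert-butyllithium on a lactone; re-closure of the freed alkoxide onto C6, or transannular oxa-Michael addition to C4, before silylation.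
- Fallback: it sets out from 17 and returns at 25.
 - The β-lactone 17 is opened at its acyl carbon with MeNH(OMe)·HCl and Me2AlCl. The freed O8 closes the five-membered lactone on the methyl ester to give the Weinreb amide lactone F1.
 - Cp2Zr(H)Cl reduces the amide, leaving the lactone alone, to the C6 aldehyde F2.
 - A Nozaki–Hiyama–Kishi macrocyclisation (CrCl2, catalytic NiCl2, DMSO/THF, high dilution) joins C5 and C6 directly under neutral conditions and should give allylic alcohol 25.

2. Step 9.
- What may go wrong: amine-induced migration of C10=C14 into conjugation with the aldehyde; ketene dimerisation; eroded enantio- or cis-selectivity with the ester-bearing ketene.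
- Fallback: it sets out from 14 and returns at 20, so step 10 is bypassed as well.
 - (R)-4-Benzyl-1,3-oxazolidin-2-one is N-acylated with 15 (n-BuLi, THF) to the succinyl imide F3.
 - Its Bu2BOTf/Et3N Evans syn-aldol reaction with 14, with lactonisation on work-up, gives the imide lactone F4.
 - LiOH/H2O2 followed by dilute HCl removes the auxiliary and the silyl group to give the hydroxy acid F5.
 - Shiina lactonisation (2-methyl-6-nitrobenzoic anhydride, DMAP, high dilution) closes the seven-membered lactone of 20.

3. Step 12.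
- What may go wrong: poor facial selectivity of hydride delivery to the flexible ten-membered enone.
- Fallback: it sets out from 24 and returns at 25.
 - The reduction product of the wrong face, the 6β-alcohol F6, is inverted by a Mitsunobu reaction (4-nitrobenzoic acid, PPh3, DIAD) to the 6α 4-nitrobenzoate F7.
 - Mild methanolysis (K2CO3, MeOH, 0 °C) then gives 25.

**Further compounds**
F1 | step 11 | Weinreb amide lactone, trans-(7R,8S) five-membered lactone with C6 N-methoxy-N-methylamide and 1-OTES | CON(C)C(=O)[C@@H]1CC(=O)O[C@H]1CC(=C)[C@@H](O[Si](CC)(CC)CC)CC/C(C)=C\I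
F2 | step 11 | C6 aldehyde of the same lactone | O=C[C@@H]1CC(=O)O[C@H]1CC(=C)[C@@H](O[Si](CC)(CC)CC)CC/C(C)=C\I
F3 | step 9 | (R)-4-benzyl-3-(4-methoxy-4-oxobutanoyl)-1,3-oxazolidin-2-one | COC(=O)CCC(=O)N1[C@H](Cc2ccccc2)COC1=O
F4 | step 9 | imide lactone, trans five-membered lactone with C6 acyl oxazolidinone and 1-OTES | O=C([C@@H]1CC(=O)O[C@H]1CC(=C)[C@@H](O[Si](CC)(CC)CC)CC/C(C)=C\I)N1[C@H](Cc2ccccc2)COC1=O
F5 | step 9 | hydroxy acid, trans five-membered lactone with C6 carboxylic acid and free 1-OH | OC(=O)[C@@H]1CC(=O)O[C@H]1CC(=C)[C@@H](O)CC/C(C)=C\I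
F6 | step 12 | 6β-alcohol (C6 epimer of 25) | C1C(=O)O[C@H]2CC(=C)[C@@H](O[Si](CC)(CC)CC)CC/C(C)=C\[C@H](O)[C@H]12
F7 | step 12 | 6α 4-nitrobenzoate of 25 | C1C(=O)O[C@H]2CC(=C)[C@@H](O[Si](CC)(CC)CC)CC/C(C)=C\[C@@H](OC(=O)c3ccc(cc3)[N+](=O)[O-])[C@H]12
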